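The pyran ring is disconnected at O1–C2 and C4a–C4. This frees ring A with its oxygen as a 2-hydroxyarylboronic acid and leaves C2–C3–C4 with all three side chains as an acyclic all-syn 1,3-diol. The key step exploits that C4 is an allylic carbinol carbon conjugated through the styryl C=C to the 4-oxyphenyl ring, and C2 a benzylic carbinol carbon on the 2,4-dimethoxyphenyl ring: a latent 1,3-dielectrophile whose two oxygens template the boron. In one flask zerovalent palladium transfers the aryl group to C4 with inversion, then acid closes O1 onto C2. C3 stems from an asymmetric syn-aldol reaction.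

Key step: step 5

Remark: (2-hydroxy-4-methoxyphenyl)boronic acid is taken as a purchasable building block, and the face selectivity of the (−)-isopinocampheyl boron triflate is assigned by analogy with ethyl ketone aldol additions, so the antipodal reagent would replace it if the sense proved opposite.

Step 1
Reactants: 1 4-(4-hydroxyphenyl)butan-2-one; 2 4-hydroxybenzaldehyde
Product: 3 (E)-1,5-bis(4-hydroxyphenyl)pent-1-en-3-one
Conditions: KOH (4 equiv), EtOH/H2O, 23 °C; then aq. HCl to pH 5
Reagents that add atoms: none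
Why: Claisen–Schmidt condensation: under base the methyl ketone should condense at its less hindered methyl group, and E1cB dehydration should give the conjugated E-enone (no stereocentre).

Step 2
Reactants: 3 (E)-1,5-bis(4-hydroxyphenyl)pent-1-en-3-one
Product: 4 (E)-1,5-bis[4-(tert-butyldimethylsilyloxy)phenyl]pent-1-en-3-one
Conditions: TBSCl (2.4 equiv), imidazole (5 equiv), DMF, 23 °C
Reagents that add atoms: tert-butyldimethylsilyl chloride (TBSCl), CC(C)(C)[Si](C)(C)Cl
Why: Imidazole-promoted silyl ether formation masks both phenols for the boron aldol and the palladium step and leaves the enone untouched.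

Step 3
Reactants: 4 (E)-1,5-bis[4-(tert-butyldimethylsilyloxy)phenyl]pent-1-en-3-one; 5 2,4-dimethoxybenzaldehyde
Product: 7 (1E,4S,5S)-4-[4-(tert-butyldimethylsilyloxy)benzyl]-1-[4-(tert-butyldimethylsilyloxy)phenyl]-5-(2,4-dimethoxyphenyl)-5-hydroxypent-1-en-3-one, via Z-enol diisopinocampheylborinate 6 (not isolated)
Conditions: (−)-Ipc2BOTf (1.3 equiv), i-Pr2NEt (1.6 equiv), CH2Cl2, −78 °C; 5, −78 to −20 °C; then H2O2, pH 7 buffer, MeOH, 0 °C
Reagents that add atoms: none
Why: Reagent-controlled boron aldol reaction: triflate and amine should give the Z-enol borinate 6, whose chair-like Zimmerman–Traxler transition state delivers the syn adduct, and the isopinocampheyl ligands select the aldehyde face, which sets C4 and C5 of 7 as (4S,5S).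

Step 4
Reactants: 7 (1E,4S,5S)-4-[4-(tert-butyldimethylsilyloxy)benzyl]-1-[4-(tert-butyldimethylsilyloxy)phenyl]-5-(2,4-dimethoxyphenyl)-5-hydroxypent-1-en-3-one
Product: 9 (1S,2R,3S,4E)-2-[4-(tert-butyldimethylsilyloxy)benzyl]-5-[4-(tert-butyldimethylsilyloxy)phenyl]-1-(2,4-dimethoxyphenyl)pent-4-ene-1,3-diol, via diethylboryl aldolate chelate 8 (not isolated)
Conditions: Et2BOMe (1.1 equiv), THF/MeOH 4:1, −78 °C; NaBH4 (1.2 equiv); then MeOH co-evaporation
Reagents that add atoms: none
Why: Narasaka–Prasad reduction: the boron chelate 8 fixes a half-chair in which external hydride adds axially to the ketone, which should give the 1,3-syn diol by 1,2-reduction and sets the new carbinol centre as (3S).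

Step 5
Reactants: 9 (1S,2R,3S,4E)-2-[4-(tert-butyldimethylsilyloxy)benzyl]-5-[4-(tert-butyldimethylsilyloxy)phenyl]-1-(2,4-dimethoxyphenyl)pent-4-ene-1,3-diol; 10 (2-hydroxy-4-methoxyphenyl)boronic acid
Product: 13 (2R,3R,4R)-3-[4-(tert-butyldimethylsilyloxy)benzyl]-4-[(E)-2-[4-(tert-butyldimethylsilyloxy)phenyl]vinyl]-2-(2,4-dimethoxyphenyl)-7-methoxychroman, via cyclic boronic ester 11 (not isolated), via ortho-allylated phenol 12 (not isolated)
Conditions: Pd(PPh3)4 (5 mol %), 10 (1.5 equiv), 1,4-dioxane, 80 °C; then TsOH·H2O (0.3 equiv), 23 °C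
Reagents that add atoms: none
Why: Diol 9 and boronic acid 10 should first condense to the six-membered cyclic boronic ester 11; zerovalent palladium then ionises its allylic C4–O bond from the face opposite to the oxygen, the released boron-bound oxygen binds palladium so that the aryl group is handed over within the complex, and reductive elimination joins the ipso carbon (C4a) to C4 to give 12, after which TsOH ionises the 2,4-dimethoxybenzylic C2–O bond and the phenol oxygen O1 captures C2. The closest known reaction types are the base-free Suzuki–Miyaura-type coupling of free allylic alcohols with arylboronic acids, which runs with net inversion, and the acid-catalysed cyclodehydration of 1-aryl-3-(2-hydroxyphenyl)propan-1-ols to flavans. The only ring of the product that is closed, the pyran ring, is completed by the O1–C2 bond in a six-membered exo closure of the phenol oxygen onto the trigonal benzylic cation (6-exo-trig), the dioxaborinane of 11 being a transient template. C4 is set by stereospecific inversion of the (3S)-carbinol of 9 (anti oxidative addition, then aryl delivery from palladium), C3 is carried over from the aldol step, and C2 is set by reversible capture of the cation, which should settle on the all-equatorial 2,3-trans isomer (the isomer that direct invertive displacement would also give). The step needs C–C bond formation at C4 and not at the benzylic styryl terminus, at oxygen or at another ring position, which is secured by ipso transfer from boron, by the O–B tether from C2 that reaches C4 and by retention of styrene conjugation; it also needs O1 to attack C2 only after the C–C bond exists, which is secured because the benzylic alcohol stays inert until acid is added.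

Step 6
Reactants: 13 (2R,3R,4R)-3-[4-(tert-butyldimethylsilyloxy)benzyl]-4-[(E)-2-[4-(tert-butyldimethylsilyloxy)phenyl]vinyl]-2-(2,4-dimethoxyphenyl)-7-methoxychroman
Product: 14 caraganin C
Conditions: TBAF (2.5 equiv), AcOH (2.5 equiv), THF, 0 °C
Reagents that add atoms: none
Why: Fluoride-mediated desilylation of the two aryl silyl ethers, buffered with acetic acid so that the phenoxides and the acid-labile benzylic ether at C2 see neither strong base nor strong acid; no stereocentre is touched.

Compound list
1 | 4-(4-hydroxyphenyl)butan-2-one | CC(=O)CCc1ccc(O)cc1 | starting material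
2 | 4-hydroxybenzaldehyde | O=Cc1ccc(O)cc1 | starting material
3 | (E)-1,5-bis(4-hydroxyphenyl)pent-1-en-3-one | O=C(CCc1ccc(O)cc1)/C=C/c1ccc(O)cc1 | intermediate
4 | (E)-1,5-bis[4-(tert-butyldimethylsilyloxy)phenyl]pent-1-en-3-one | CC(C)(C)[Si](C)(C)Oc1ccc(CCC(=O)/C=C/c2ccc(O[Si](C)(C)C(C)(C)C)cc2)cc1 | intermediate
5 | 2,4-dimethoxybenzaldehyde | COc1ccc(C=O)c(OC)c1 | starting material
6 | (1E,3Z)-1,5-bis[4-(tert-butyldimethylsilyloxy)phenyl]penta-1,3-dien-3-yl diisopinocampheylborinate (Z-enol borinate, not isolated) | CC(C)(C)[Si](C)(C)Oc1ccc(C/C=C(\OB([C@@H]2C[C@@H]3C[C@H]([C@H]2C)C3(C)C)[C@@H]2C[C@@H]3C[C@H]([C@H]2C)C3(C)C)/C=C/c2ccc(O[Si](C)(C)C(C)(C)C)cc2)cc1 | intermediate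
7 | (1E,4S,5S)-4-[4-(tert-butyldimethylsilyloxy)benzyl]-1-[4-(tert-butyldimethylsilyloxy)phenyl]-5-(2,4-dimethoxyphenyl)-5-hydroxypent-1-en-3-one | COc1ccc(c(OC)c1)[C@@H](O)[C@H](Cc1ccc(O[Si](C)(C)C(C)(C)C)cc1)C(=O)/C=C/c1ccc(O[Si](C)(C)C(C)(C)C)cc1 | intermediate
8 | O-diethylboryl derivative of 7 (diethylboryl aldolate chelate, not isolated) | CCB(CC)O[C@H](c1ccc(OC)cc1OC)[C@H](Cc1ccc(O[Si](C)(C)C(C)(C)C)cc1)C(=O)/C=C/c1ccc(O[Si](C)(C)C(C)(C)C)cc1 | intermediate
9 | (1S,2R,3S,4E)-2-[4-(tert-butyldimethylsilyloxy)benzyl]-5-[4-(tert-butyldimethylsilyloxy)phenyl]-1-(2,4-dimethoxyphenyl)pent-4-ene-1,3-diol | COc1ccc(c(OC)c1)[C@@H](O)[C@H](Cc1ccc(O[Si](C)(C)C(C)(C)C)cc1)[C@@H](O)/C=C/c1ccc(O[Si](C)(C)C(C)(C)C)cc1 | intermediate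
10 | (2-hydroxy-4-methoxyphenyl)boronic acid | COc1ccc(B(O)O)c(O)c1 | starting material
11 | (4S,5R,6S)-5-[4-(tert-butyldimethylsilyloxy)benzyl]-6-[(E)-2-[4-(tert-butyldimethylsilyloxy)phenyl]vinyl]-4-(2,4-dimethoxyphenyl)-2-(2-hydroxy-4-methoxyphenyl)-1,3,2-dioxaborinane (cyclic boronic ester, not isolated) | COc1ccc(B2O[C@H](c3ccc(OC)cc3OC)[C@H](Cc3ccc(O[Si](C)(C)C(C)(C)C)cc3)[C@H](/C=C/c3ccc(O[Si](C)(C)C(C)(C)C)cc3)O2)c(O)c1 | intermediate
12 | (1S,2R,3R,4E)-2-[4-(tert-butyldimethylsilyloxy)benzyl]-5-[4-(tert-butyldimethylsilyloxy)phenyl]-1-(2,4-dimethoxyphenyl)-3-(2-hydroxy-4-methoxyphenyl)pent-4-en-1-ol (ortho-allylated phenol, not isolated) | COc1ccc(c(O)c1)[C@H](/C=C/c1ccc(O[Si](C)(C)C(C)(C)C)cc1)[C@@H](Cc1ccc(O[Si](C)(C)C(C)(C)C)cc1)[C@H](O)c1ccc(OC)cc1OC | intermediate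
13 | (2R,3R,4R)-3-[4-(tert-butyldimethylsilyloxy)benzyl]-4-[(E)-2-[4-(tert-butyldimethylsilyloxy)phenyl]vinyl]-2-(2,4-dimethoxyphenyl)-7-methoxychroman | COc1ccc2c(c1)O[C@@H](c1ccc(OC)cc1OC)[C@H](Cc1ccc(O[Si](C)(C)C(C)(C)C)cc1)[C@H]2/C=C/c1ccc(O[Si](C)(C)C(C)(C)C)cc1 | intermediate
14 | caraganin C, (2R,3R,4R)-2-(2,4-dimethoxyphenyl)-3-(4-hydroxybenzyl)-4-[(E)-2-(4-hydroxyphenyl)vinyl]-7-methoxychroman | COc1ccc2c(c1)O[C@@H](c1ccc(OC)cc1OC)[C@H](Cc1ccc(O)cc1)[C@H]2/C=C/c1ccc(O)cc1 | target

Total step count: 6. Longest linear sequence: 6 steps (1 to 14).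

Steps most likely to fail

Step 5 (key step). After ionisation, the allyl palladium complex may be captured by an oxygen nucleophile (ether formation), or lose a β-hydrogen from C3 to give a diene, before the aryl group reaches the hindered C4; palladium–palladium exchange may also erode the configuration at C4. The fallback is a metal-free cationic (3+3) annulation that sets out from 9 and comes back at 13. Diol 9 and commercial 3-methoxyphenol (3 equiv) are treated with Bi(OTf)3 (5 mol %) in HFIP/CH2Cl2 from −20 to 23 °C. Friedel–Crafts allylation at C4 through the aryl-stabilised allyl cation should give 12 in the flask, and dehydrative closure of O1 onto C2 follows under the same acid. In this variant C4 and C2 are set under thermodynamic control by the C3 stereocentre. No new compound is made (F0).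

Step 3. The isopinocampheyl ligands may discriminate poorly between the faces of the electron-rich aromatic aldehyde, and retro-aldol cleavage may occur during the oxidative work-up. The fallback uses auxiliary control, sets out from 5 and comes back at 7. Commercial 3-(4-hydroxyphenyl)propanoic acid is silylated (TBSCl, imidazole; then K2CO3, MeOH/H2O) to 3-[4-(tert-butyldimethylsilyloxy)phenyl]propanoic acid F1. F1 is activated with PivCl/Et3N and joined to lithiated (S)-4-benzyloxazolidin-2-one to give (S)-4-benzyl-3-{3-[4-(tert-butyldimethylsilyloxy)phenyl]propanoyl}oxazolidin-2-one F2. Evans syn-aldol reaction of F2 with 5 (Bu2BOTf, i-Pr2NEt, CH2Cl2, −78 °C) should give (S)-4-benzyl-3-[(2S,3S)-2-[4-(tert-butyldimethylsilyloxy)benzyl]-3-(2,4-dimethoxyphenyl)-3-hydroxypropanoyl]oxazolidin-2-one F3. Transamidation (MeONHMe·HCl, AlMe3) gives the Weinreb amide (2S,3S)-2-[4-(tert-butyldimethylsilyloxy)benzyl]-3-(2,4-dimethoxyphenyl)-3-hydroxy-N-methoxy-N-methylpropanamide F4. Takai olefination of commercial 4-(tert-butyldimethylsilyloxy)benzaldehyde (CrCl2, CHI3) gives (E)-tert-butyl[4-(2-iodovinyl)phenoxy]dimethylsilane F5. Iodine–lithium exchange (t-BuLi, −78 °C) turns F5 into (E)-{2-[4-(tert-butyldimethylsilyloxy)phenyl]vinyl}lithium F6, and addition of F6 (2.5 equiv) to F4 should give 7.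

Step 4. Conjugate reduction of the enone may compete, and 1,3-syn induction may be incomplete because the benzyl group on the α-carbon hinders the chelate-controlled hydride approach. The fallback replaces chelation control by catalyst control, sets out from 7 and comes back at 9. It is a Corey–Bakshi–Shibata 1,2-reduction with the oxazaborolidine enantiomer that delivers the (3S)-carbinol (expected to be (S)-Me-CBS if the styryl group acts as the large substituent) and catecholborane in excess for the free hydroxyl, in toluene at −78 °C. No new compound is made (F0).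

Further compounds
F0 | step 5 | none | none
F1 | step 3 | 3-[4-(tert-butyldimethylsilyloxy)phenyl]propanoic acid | CC(C)(C)[Si](C)(C)Oc1ccc(CCC(=O)O)cc1
F2 | step 3 | (S)-4-benzyl-3-{3-[4-(tert-butyldimethylsilyloxy)phenyl]propanoyl}oxazolidin-2-one | CC(C)(C)[Si](C)(C)Oc1ccc(CCC(=O)N2[C@@H](Cc3ccccc3)COC2=O)cc1
F3 | step 3 | (S)-4-benzyl-3-[(2S,3S)-2-[4-(tert-butyldimethylsilyloxy)benzyl]-3-(2,4-dimethoxyphenyl)-3-hydroxypropanoyl]oxazolidin-2-one | COc1ccc(c(OC)c1)[C@@H](O)[C@H](Cc1ccc(O[Si](C)(C)C(C)(C)C)cc1)C(=O)N1[C@@H](Cc2ccccc2)COC1=O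
F4 | step 3 | (2S,3S)-2-[4-(tert-butyldimethylsilyloxy)benzyl]-3-(2,4-dimethoxyphenyl)-3-hydroxy-N-methoxy-N-methylpropanamide | COc1ccc(c(OC)c1)[C@@H](O)[C@H](Cc1ccc(O[Si](C)(C)C(C)(C)C)cc1)C(=O)N(C)OC
F5 | step 3 | (E)-tert-butyl[4-(2-iodovinyl)phenoxy]dimethylsilane | CC(C)(C)[Si](C)(C)Oc1ccc(/C=C/I)cc1
F6 | step 3 | (E)-{2-[4-(tert-butyldimethylsilyloxy)phenyl]vinyl}lithium | [Li]/C=C/c1ccc(O[Si](C)(C)C(C)(C)C)cc1
F0 | step 4 | none | none
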